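The route rests on disconnecting C3=C4, the only alkene of the pyran ring (chromene numbering). C4 is attached to C4a of ring A and C3 to the quaternary C2 bound to O1, so both halves can be placed on neighbouring ring A positions as simple alkenes. Ring-closing metathesis then forms C3=C4, closes the pyran and gives the target directly, leaving ring A and the C6 diketone chain untouched. The precursor is the complete 2-hydroxyaryl phenyl 1,3-diketone. It bears a 1,1-dimethylallyl ether at the future O1 and an ortho (E)-propenyl group at the future C4a, and is built from 2',4'-dihydroxy-6'-methoxyacetophenone.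

Key step: step 7

Assumption: the 1,3-diketones are drawn as diketo tautomers although they should exist largely as chelated enols, and both forms count as one compound here. In steps 1 to 6 ring A carries acetophenone locants (C1 bears the acyl group).

Step 1
Reactants: 1 2',4'-dihydroxy-6'-methoxyacetophenone; 2 allyl bromide
Product: 3 1-(4-allyloxy-2-hydroxy-6-methoxyphenyl)ethanone
Conditions: K2CO3 (1.1 equiv), 2 (1.05 equiv), acetone, reflux
Reagents that add atoms: allyl bromide (2), C=CCBr
Why: Williamson ether synthesis (SN2): the 2-OH is tied up in a hydrogen bond to the acetyl carbonyl, so about one equivalent of mild base should deprotonate only the more acidic 4-OH para to the ketone, which then displaces bromide from 2.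

Step 2
Reactants: 3 1-(4-allyloxy-2-hydroxy-6-methoxyphenyl)ethanone
Product: 5 1-(3-allyl-2,4-dihydroxy-6-methoxyphenyl)ethanone, via 6-allylcyclohexa-2,4-dienone 4 (not isolated)
Conditions: N,N-diethylaniline, 195 °C, N2
Reagents that add atoms: none
Why: Aromatic Claisen rearrangement: the hydrogen-bonded chelate of the 2-OH and the acetyl group localises double-bond character in C3=C4 of ring A, so the [3,3] shift should deliver the allyl group to C3 between the two oxygens rather than to C5, and the racemic sp3 carbon of dienone 4 disappears on tautomerisation to phenol 5.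

Step 3
Reactants: 5 1-(3-allyl-2,4-dihydroxy-6-methoxyphenyl)ethanone
Product: 6 1-[2,4-dihydroxy-6-methoxy-3-[(E)-prop-1-enyl]phenyl]ethanone
Conditions: RuClH(CO)(PPh3)3 (3 mol %), toluene, 80 °C
Reagents that add atoms: none
Why: Ruthenium hydride catalysed alkene isomerisation by reversible hydrometallation and β-hydride elimination should move the terminal alkene one position into conjugation with ring A under thermodynamic control, which favours the (E)-propenyl isomer and leaves the phenols and the ketone alone.

Step 4
Reactants: 7 2-methylbut-3-en-2-ol; 8 di-tert-butyl dicarbonate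
Product: 10 tert-butyl 2-methylbut-3-en-2-yl carbonate, via lithium 2-methylbut-3-en-2-olate 9 (not isolated)
Conditions: n-BuLi (1.0 equiv), THF, −78 to 0 °C; 8 (1.05 equiv), 0 °C to rt; H2O work-up
Reagents that add atoms: di-tert-butyl dicarbonate (8), CC(C)(C)OC(=O)OC(=O)OC(C)(C)C
Why: O-acylation of an alkoxide by a dicarbonate: the hindered tertiary allylic alcohol is first turned into the strongly nucleophilic lithium alkoxide 9, which attacks one carbonyl group of 8 and expels tert-butyl carbonate, which falls apart to CO2 and tert-butoxide.

Step 5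
Reactants: 6 1-[2,4-dihydroxy-6-methoxy-3-[(E)-prop-1-enyl]phenyl]ethanone; 10 tert-butyl 2-methylbut-3-en-2-yl carbonate
Product: 11 1-[2-hydroxy-6-methoxy-4-(2-methylbut-3-en-2-yloxy)-3-[(E)-prop-1-enyl]phenyl]ethanone
Conditions: Pd(PPh3)4 (3 mol %), 10 (1.3 equiv), THF, 0–5 °C, work-up below 30 °C
Reagents that add atoms: tert-butyl 2-methylbut-3-en-2-yl carbonate (10), CC(C)(C)OC(=O)OC(C)(C)C=C
Why: Tsuji–Trost type decarboxylative O-allylation: zerovalent palladium ionises 10 to a cationic 1,1-dimethylallyl palladium complex, CO2 and tert-butoxide, the alkoxide deprotonates the free 4-OH (the 2-OH stays chelated and is flanked on both sides), and under kinetic control near 0 °C the phenoxide should attack the more substituted allyl terminus to give the tertiary ether, a step placed before diketone formation because a 1,3-diketone would be C-allylated.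

Step 6
Reactants: 11 1-[2-hydroxy-6-methoxy-4-(2-methylbut-3-en-2-yloxy)-3-[(E)-prop-1-enyl]phenyl]ethanone; 12 benzoyl chloride
Product: 14 1-[2-hydroxy-6-methoxy-4-(2-methylbut-3-en-2-yloxy)-3-[(E)-prop-1-enyl]phenyl]-3-phenylpropane-1,3-dione, via dilithium phenoxide-enolate 13 (not isolated)
Conditions: LiN(SiMe3)2 (3.2 equiv), THF, −78 to −10 °C; 12 (1.0 equiv), −78 to 0 °C; AcOH quench at 0 °C
Reagents that add atoms: benzoyl chloride (12), O=C(Cl)c1ccccc1
Why: Crossed Claisen condensation of an o-hydroxyacetophenone dianion, the direct form of the Baker–Venkataraman route: dianion 13 should be benzoylated at its enolate carbon by 12, the third equivalent of base deprotonates the acidic product and so blocks a second acylation, and the cold basic medium followed by a mild AcOH quench spares the heat- and acid-labile tertiary allyl ether.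

Step 7
Reactants: 14 1-[2-hydroxy-6-methoxy-4-(2-methylbut-3-en-2-yloxy)-3-[(E)-prop-1-enyl]phenyl]-3-phenylpropane-1,3-dione
Product: 15 1-(5-hydroxy-7-methoxy-2,2-dimethyl-2H-chromen-6-yl)-3-phenylpropane-1,3-dione
Conditions: second-generation Grubbs catalyst RuCl2(=CHPh)(H2IMes)(PCy3) (5 mol %), CH2Cl2 (0.01 M), 35–40 °C, argon sparge
Reagents that add atoms: none
Why: Loss of PCy3 from RuCl2(=CHPh)(H2IMes)(PCy3) gives the active 14-electron alkylidene, which should load on the only terminal alkene, the vinyl group of the ether, then add across the neighbouring propenyl C=C in an intramolecular [2+2] step, and cycloreversion of the ruthenacyclobutane releases 15 together with a ruthenium ethylidene that gives up propene when it picks up the vinyl group of the next molecule of 14. The closest known reaction type is the ring-closing metathesis of o-alkenylaryl allyl ethers to 2H-chromenes. The pyran ring is closed as a six-membered ring by joining the alkene carbon on C4a to the alkene carbon on C2, two partners held ortho to each other on ring A, with help from the gem-dimethyl group at C2 and from the escape of propene. No stereocentre is formed, the ring allows only a cis C3=C4 bond, and the geometry of the propenyl group is lost with the propene, so its isomeric purity does not matter. The selectivity needed is one of rates: the tertiary allyl aryl ether still has a free ortho carbon (C8) open to an aromatic Claisen shift and it ionises under acid, so closure must win at or below 40 °C in a neutral medium, which the proximity of the two alkenes secures, while high dilution holds back cross-metathesis. The 5-OH is hydrogen-bonded to the C6 carbonyl group and the diketone is locked in its own enol chelate, so neither should bind ruthenium strongly.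

Compound list
1 | 2',4'-dihydroxy-6'-methoxyacetophenone | COc1cc(O)cc(O)c1C(C)=O | starting material
2 | allyl bromide | C=CCBr | starting material
3 | 1-(4-allyloxy-2-hydroxy-6-methoxyphenyl)ethanone | COc1cc(OCC=C)cc(O)c1C(C)=O | intermediate
4 | 4-acetyl-6-allyl-5-hydroxy-3-methoxycyclohexa-2,4-dien-1-one (racemic, transient) | COC1=CC(=O)C(CC=C)C(O)=C1C(C)=O | intermediate
5 | 1-(3-allyl-2,4-dihydroxy-6-methoxyphenyl)ethanone | COc1cc(O)c(CC=C)c(O)c1C(C)=O | intermediate
6 | 1-[2,4-dihydroxy-6-methoxy-3-[(E)-prop-1-enyl]phenyl]ethanone | COc1cc(O)c(/C=C/C)c(O)c1C(C)=O | intermediate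
7 | 2-methylbut-3-en-2-ol | CC(C)(O)C=C | starting material
8 | di-tert-butyl dicarbonate | CC(C)(C)OC(=O)OC(=O)OC(C)(C)C | starting material
9 | lithium 2-methylbut-3-en-2-olate | [Li+].[O-]C(C)(C)C=C | intermediate
10 | tert-butyl 2-methylbut-3-en-2-yl carbonate | CC(C)(C)OC(=O)OC(C)(C)C=C | intermediate
11 | 1-[2-hydroxy-6-methoxy-4-(2-methylbut-3-en-2-yloxy)-3-[(E)-prop-1-enyl]phenyl]ethanone | COc1cc(OC(C)(C)C=C)c(/C=C/C)c(O)c1C(C)=O | intermediate
12 | benzoyl chloride | O=C(Cl)c1ccccc1 | starting material
13 | dilithium phenoxide-enolate of 11 | COc1cc(OC(C)(C)C=C)c(/C=C/C)c([O-])c1C([O-])=C.[Li+].[Li+] | intermediate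
14 | 1-[2-hydroxy-6-methoxy-4-(2-methylbut-3-en-2-yloxy)-3-[(E)-prop-1-enyl]phenyl]-3-phenylpropane-1,3-dione | COc1cc(OC(C)(C)C=C)c(/C=C/C)c(O)c1C(=O)CC(=O)c1ccccc1 | intermediate
15 | 1-(5-hydroxy-7-methoxy-2,2-dimethyl-2H-chromen-6-yl)-3-phenylpropane-1,3-dione | COc1cc2c(c(O)c1C(=O)CC(=O)c1ccccc1)C=CC(C)(C)O2 | target

Total step count: 7.
Longest linear sequence: 6 steps (1, 2, 3, 5, 6, 7). Step 4 is a one-step side branch.

Steps most likely to fail

**Step 7.**
- Risk: the catalyst may load slowly on the vinyl group next to the quaternary carbon, and the enolised diketone may sequester part of the ruthenium. The aromatic Claisen shift or ionisation of the tertiary ether could then overtake ring closure.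
- Fallback: this sets out from 1 and comes back at 15, building the pyran by electrocyclisation instead of metathesis.
- Compound 1 is heated with 3-methylbut-2-enal and catalytic ethylenediammonium diacetate in toluene at reflux.
- Knoevenagel-type attack through C3 should give the o-quinone methide 4-acetyl-5-hydroxy-3-methoxy-6-(3-methylbut-2-enylidene)cyclohexa-2,4-dien-1-one F1 (not isolated).
- Oxa-6π electrocyclisation of F1 onto the unchelated oxygen should give 1-(5-hydroxy-7-methoxy-2,2-dimethyl-2H-chromen-6-yl)ethanone F2.
- LiN(SiMe3)2 in THF then converts F2 into the dilithium phenoxide-enolate of the chromenyl ketone F3 (not isolated). This is benzoylated by 12 and quenched with AcOH as in step 6, arriving at 15.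

**Step 5.**
- Risk: branched selectivity may erode because zerovalent palladium can re-ionise the tertiary ether, causing drift toward the linear prenyl ether. Over-alkylation at the chelated hydroxyl is also possible.
- Fallback: this sets out from 6 and comes back at 11, making the tertiary C–O bond by propargylic substitution, which has no linear outlet.
- Compound 6 is treated with 3-chloro-3-methylbut-1-yne, catalytic CuCl2·2H2O and DBU in MeCN at 0 °C. This should give 1-[2-hydroxy-6-methoxy-4-(2-methylbut-3-yn-2-yloxy)-3-[(E)-prop-1-enyl]phenyl]ethanone F4.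
- Semihydrogenation of the terminal alkyne (H2, 1 atm, Pd/CaCO3 poisoned with Pb(OAc)2, quinoline, EtOAc, rt) then gives 11.

**Step 2.**
- Risk: regiocontrol of the [3,3] shift may be incomplete, with migration to C5 competing with migration to C3.
- Fallback: this sets out from 1 and comes back at 5, delivering the allyl group from the 2-oxygen, whose only free ortho carbon is C3.
- Compound 1 is masked selectively at the unchelated hydroxyl (MOMCl, K2CO3, acetone, rt) as 1-[2-hydroxy-6-methoxy-4-(methoxymethoxy)phenyl]ethanone F5.
- F5 is allylated with 2 (K2CO3, DMF, 60 °C) to 1-[2-allyloxy-6-methoxy-4-(methoxymethoxy)phenyl]ethanone F6.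
- Heating F6 in N,N-diethylaniline at 190 °C should lead through 2-acetyl-6-allyl-3-methoxy-5-(methoxymethoxy)cyclohexa-2,4-dien-1-one F7 (not isolated) to 1-[3-allyl-2-hydroxy-6-methoxy-4-(methoxymethoxy)phenyl]ethanone F8.
- The acetal of F8 is removed with HCl in MeOH at 45 °C to give 5.

Further compounds
F1 | step 7 | 4-acetyl-5-hydroxy-3-methoxy-6-(3-methylbut-2-enylidene)cyclohexa-2,4-dien-1-one | COC1=CC(=O)C(=CC=C(C)C)C(O)=C1C(C)=O
F2 | step 7 | 1-(5-hydroxy-7-methoxy-2,2-dimethyl-2H-chromen-6-yl)ethanone | COc1cc2c(c(O)c1C(C)=O)C=CC(C)(C)O2
F3 | step 7 | dilithium phenoxide-enolate of the chromenyl ketone | COc1cc2c(c([O-])c1C([O-])=C)C=CC(C)(C)O2.[Li+].[Li+]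
F4 | step 5 | 1-[2-hydroxy-6-methoxy-4-(2-methylbut-3-yn-2-yloxy)-3-[(E)-prop-1-enyl]phenyl]ethanone | COc1cc(OC(C)(C)C#C)c(/C=C/C)c(O)c1C(C)=O
F5 | step 2 | 1-[2-hydroxy-6-methoxy-4-(methoxymethoxy)phenyl]ethanone | COCOc1cc(O)c(C(C)=O)c(OC)c1
F6 | step 2 | 1-[2-allyloxy-6-methoxy-4-(methoxymethoxy)phenyl]ethanone | COCOc1cc(OCC=C)c(C(C)=O)c(OC)c1
F7 | step 2 | 2-acetyl-6-allyl-3-methoxy-5-(methoxymethoxy)cyclohexa-2,4-dien-1-one | COCOC1=CC(OC)=C(C(C)=O)C(=O)C1CC=C
F8 | step 2 | 1-[3-allyl-2-hydroxy-6-methoxy-4-(methoxymethoxy)phenyl]ethanone | COCOc1cc(OC)c(C(C)=O)c(O)c1CC=C
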